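(The numbers are those of an exercise, and the outcome is calculated.)

We begin with the substrate left over, since the amber tank runs its split of substrate at that level.

- red: substrate 0.10 M; time 20 min; a closed flask charged with all of it at once and left for 20 min
- amber: substrate 0.10 M; a single well-mixed tank run continuously and read at steady state, 20 min in it on average

1. the set-up with the highest share of single ring in all that became single ring or open dimer or open trimer or ring dimer or isomer of the product, at the outlet or at the end ("none" if the first two lie within 2 percentage points) (red / amber / none)
2. share of single ring in all that became single ring or open dimer or open trimer or ring dimer or isomer of the product, at the outlet or at the end, red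
3. share of single ring in all that became single ring or open dimer or open trimer or ring dimer or isomer of the product, at the outlet or at the end, amber

- percent here means substrate units held: one open dimer or ring dimer counts as two
- percent here means substrate units held: one open trimer counts as three
- a doubled species enters its step squared and goes two at a time
- the stated concentrations are those of everything mixed, before any reaction; amounts are the same in each set-up
- run time (red): 20 min

    substrate + open dimer → open trimer (k1 = 0.00395 M⁻¹ s⁻¹)
    single ring ⇌ isomer of the product (K2 = 0.35, k2 = 5.46 × 10⁻⁴ s⁻¹)
    substrate → single ring (k3 = 7.96 × 10⁻⁴ s⁻¹)
    open dimer → ring dimer (k4 = 0.00138 s⁻¹)
    2 substrate → open dimer (k5 = 0.0226 M⁻¹ s⁻¹)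

Substrate has two main exits: first-order closure to single ring and second-order formation of open dimer, which takes two substrate units at a time. We define the crossover level c× as the ring-closure constant 7.96 × 10⁻⁴ s⁻¹ over two times the dimerisation constant 0.0226 M⁻¹ s⁻¹, the substrate level at which the two exits take equal substrate units; it is 0.0176 M. The ring fraction f = c×/(c× + c(substrate)), the instantaneous selectivity, is then the part of substrate being spent that enters single ring. It counts single ring and its isomer together. We leave out the substrate taken into open trimer.

Our small table has columns c(substrate) and f, and we read it by rows. At the charge, c(substrate) is 0.10 M and f is 15.0 %. At the end of red, integrating the two exits gives 0.00856 M and f of 67.3 %. So red climbs the table, but its substrate-weighted f is 28.9 %. In amber, the substrate balance over the mean residence time gives a quadratic with root 0.0285 M, and f stands at 38.2 %, higher than the substrate-weighted f of red. We therefore commit to amber, with both shares of single ring lower than these fractions once its isomer is split off.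

The forecast also chose amber, with 22.8 % for red and 30.8 % for amber: “the tank's low, steady substrate level favours single ring over the dimer route”.

The simulation gives amber as best, with 22.7 % for red and 30.8 % for amber.

Striking out the turning of substrate into open dimer takes red minus amber from −8.1 percentage points to 0.46 points, so amber's lead goes with that step. In amber, the substrate level of 0.0283 M gives f of 38.3 %, and amber with the isomer step struck out, both ways, gives a share of 37.8 %. For a tank at three times the residence time, the same balance gives c(substrate) of 0.0156 M and f of 53.0 %, and that tank's share of single ring, with the isomer step running, is 40.6 %.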